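Rings: upper unit A (phloroglucinol), B (catechol), C (pyran); lower unit D, E, F likewise; flavan numbering within each unit. The retrosynthesis cuts, in this order: the fourteen O-benzyl bonds; C2–C3 of ring F; the enol-ester and N,O-acetal C–O bonds on ring D; the interflavan bond C4 (ring C)–C6 (ring D).
Forward: rings A, B and C come intact from (−)-epicatechin (benzylation, C4 activation, 3-O-galloylation). Ring D comes from 3,5-bis(benzyloxy)phenol (O-allylation, Claisen rearrangement, silylation) and is joined to C4 while ring F is still open. Ring E then arrives on an N,O-acetal carbon (future C2), the allyl group is cut down to an (E)-enol gallate (future C4, C3 and 3-O-gallate), ring F is closed, and hydrogenolysis follows.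
Enabling feature: the oxygens of ring D at C5, C7 and C8a make a C4 benzylic cation strongly stabilised, so O1=C2(+), the aromatic C8a=C4a bond and C4=C3 act as a six-electron oxa-hexatriene cation that closes between C2 and C3. The enol ester carries the gallate through the closure and a hydride donor turns C4 into CH2.
Connectivity: while ring F is open, the future O1 can carry a bulky silyl group, which is meant to steer the upper unit to C6 (para to O1) and away from C8.
Stereochemistry: C2 and C3 of the upper unit come from the chiral pool; C4 is set by attack trans to the 3-acyloxy group; C2/C3 of the lower unit become cis through disrotatory closure of an (E)-oxocarbenium ion onto an (E)-enol ester, with the absolute sense assigned to a chiral Brønsted-acid counter-anion.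
Key step: step 13

Remark: 3,4,5-tris(benzyloxy)benzoyl chloride, 3,5-bis(benzyloxy)phenol and 3,4-bis(benzyloxy)benzaldehyde are taken as commercial. The N,O-acetal carbon introduced in step 10 is carried as both epimers, which is immaterial because it becomes planar in the key step.

Step 1
Reactants: 1 (−)-epicatechin
Product: 2 5,7,3',4'-tetra-O-benzyl-(−)-epicatechin
Conditions: BnBr, K2CO3, DMF, 0 °C to rt
Reagents that add atoms: benzyl bromide BrCc1ccccc1
Why: Williamson etherification: K2CO3 deprotonates only the four phenols, so benzyl bromide should give the tetrabenzyl ether while the secondary 3-OH and the (2R,3R) centres of the chiral pool stay untouched.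

Step 2
Reactants: 2 5,7,3',4'-tetra-O-benzyl-(−)-epicatechin
Product: 3 5,7,3',4'-tetra-O-benzyl-4β-(2-ethoxyethoxy)-(−)-epicatechin
Conditions: 2,3-dichloro-5,6-dicyano-1,4-benzoquinone (DDQ), 2-ethoxyethanol, CH2Cl2, rt
Reagents that add atoms: 2-ethoxyethanol CCOCCO
Why: DDQ-mediated benzylic oxidation (hydride abstraction from C4, the cation being stabilised by the ring A oxygens) followed by capture of the cation by 2-ethoxyethanol on the face opposite the 3-oxygen and the C2 aryl group should set the new C4 centre as 4β, a reaction type with close precedent on benzylated flavan-3-ols.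

Step 3
Reactants: 3 5,7,3',4'-tetra-O-benzyl-4β-(2-ethoxyethoxy)-(−)-epicatechin; 4 3,4,5-tris(benzyloxy)benzoyl chloride
Product: 5 3-O-[3,4,5-tris(benzyloxy)benzoyl] ester of 3
Conditions: 4-(dimethylamino)pyridine, pyridine, CH2Cl2, rt
Reagents that add atoms: none
Why: Nucleophile-catalysed acylation of the secondary alcohol by the acid chloride installs the upper gallate with retention at C3 and provides a participating neighbour for step 7.

Step 4
Reactants: 6 3,5-bis(benzyloxy)phenol
Product: 7 1-(allyloxy)-3,5-bis(benzyloxy)benzene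
Conditions: allyl bromide, K2CO3, acetone, reflux
Reagents that add atoms: allyl bromide C=CCBr
Why: Williamson O-allylation of the phenoxide sets up the Claisen rearrangement.

Step 5
Reactants: 7 1-(allyloxy)-3,5-bis(benzyloxy)benzene
Product: 9 2-allyl-3,5-bis(benzyloxy)phenol, via dienone 8 (not isolated)
Conditions: PhNEt2, 190 °C
Reagents that add atoms: none
Why: Aromatic Claisen rearrangement ([3,3]-sigmatropic shift to dienone 8, then tautomerisation) moves the allyl group to one of the two equivalent ortho positions, so a single phenol should result in which the three-carbon chain sits next to the future O1.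

Step 6
Reactants: 9 2-allyl-3,5-bis(benzyloxy)phenol
Product: 10 [2-allyl-3,5-bis(benzyloxy)phenoxy]tri(propan-2-yl)silane
Conditions: i-Pr3SiCl, imidazole, DMF, rt
Reagents that add atoms: chlorotri(propan-2-yl)silane CC(C)[Si](Cl)(C(C)C)C(C)C
Why: Silylation of the phenol (silyl ether formation) puts a bulky group on the future O1 that shields the neighbouring free aromatic position in step 7.

Step 7
Reactants: 5 C4-activated upper unit; 10 silylated ring D fragment (3 equiv)
Product: 12 4β-aryl flavan (upper unit bonded at C4 to C6 of ring D which carries OSi(i-Pr)3 at C8a and allyl at C4a), via C4 cation 11 (not isolated)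
Conditions: Me3SiOSO2CF3 (cat.), CH2Cl2, −78 °C
Reagents that add atoms: none
Why: Lewis-acid ionisation of the C4 acetal gives cation 11, covered on the α face by the 3-O-galloyl group, and Friedel–Crafts alkylation by the electron-rich ring of 10 from the β face should set C4 trans to the 3-acyloxy group (4β), while the triisopropylsilyl ether is expected to steer attack to the ring carbon para to it, between the two benzyloxy groups, which is the future C6 of ring D.

Step 8
Reactants: 12 silyl ether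
Product: 13 phenol (free OH at C8a of ring D)
Conditions: Bu4NF, AcOH, THF, 0 °C
Reagents that add atoms: none
Why: Fluoride-induced desilylation, buffered with acetic acid so that the ester and the upper C2 centre do not meet a strong base, frees the phenol that becomes O1.

Step 9
Reactants: 14 3,4-bis(benzyloxy)benzaldehyde
Product: 16 1-{chloro[3,4-bis(benzyloxy)phenyl]methyl}-1H-benzotriazole, via hemiaminal 15 (not isolated)
Conditions: 1H-benzotriazole, toluene, rt; then SOCl2, 0 °C to rt
Reagents that add atoms: 1H-benzotriazole c1ccc2[nH]nnc2c1; thionyl chloride O=S(Cl)Cl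
Why: Addition of benzotriazole to the aldehyde gives hemiaminal 15, whose hydroxyl group is replaced by chloride with SOCl2 (the standard preparation of 1-(α-chloroalkyl)benzotriazoles), and the chloride is used crude as a racemate.

Step 10
Reactants: 13 phenol; 16 1-{chloro[3,4-bis(benzyloxy)phenyl]methyl}-1H-benzotriazole
Product: 17 N,O-acetal (O1 of ring D carries the (benzotriazol-1-yl)[3,4-bis(benzyloxy)phenyl]methyl group)
Conditions: K2CO3, MeCN, 0 °C to rt
Reagents that add atoms: none
Why: O-Alkylation of the phenoxide by the easily ionised benzylic chloride (Williamson-type etherification with SN1 character) should give the N,O-acetal as both epimers at the new carbon, which is immaterial because this carbon becomes planar in step 13.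

Step 11
Reactants: 17 N,O-acetal with allyl group
Product: 19 arylacetaldehyde (2-oxoethyl group at C4a of ring D), via diol 18 (not isolated)
Conditions: OsO4 (cat.), NaIO4, 2,6-lutidine, dioxane–H2O, rt
Reagents that add atoms: osmium tetroxide O=[Os](=O)(=O)=O (source of the aldehyde oxygen, re-formed by NaIO4); sodium periodate [Na+].[O-]I(=O)(=O)=O
Why: Lemieux–Johnson oxidation (osmylation to diol 18 and periodate cleavage in one flask) shortens the allyl group to the arylacetaldehyde, the 2,6-lutidine buffer protecting the N,O-acetal and the electron-rich arenes being inert to OsO4.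

Step 12
Reactants: 19 arylacetaldehyde; 4 3,4,5-tris(benzyloxy)benzoyl chloride
Product: 20 (E)-enol gallate (C4a of ring D carries (E)-CH=CH–O–CO–C6H2(OBn)3)
Conditions: Et3N, 4-(dimethylamino)pyridine (cat.), CH2Cl2, −20 °C
Reagents that add atoms: none
Why: O-Acylation of the amine-generated enolate of the arylacetaldehyde (enol ester formation) should favour the (E)-enol ester because the (Z)-isomer forces the acyloxy group against the two ortho substituents of ring D, and any (Z)-isomer is removed by chromatography.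

Step 13
Reactants: 20 (E)-enol gallate N,O-acetal
Product: 23 tetradeca-O-benzyl procyanidin B-5 3,3'-di-O-gallate, via aryloxycarbenium ion 21 (not isolated), via flavan-4-yl cation 22 (not isolated)
Conditions: chiral N-triflylphosphoramide of 3,3'-bis(2,4,6-triisopropylphenyl)-1,1'-bi-2-naphthol (10 mol %), Et3SiH (1.5 equiv, added slowly), toluene, −40 °C
Reagents that add atoms: none
Why: Proposed new method: protonation of the benzotriazole nitrogen of 20 by the chiral acid expels benzotriazole and gives aryloxycarbenium ion 21, in which O1=C2, the aromatic C8a=C4a bond and C4=C3 form a six-electron oxa-hexatriene cation; thermal disrotatory 6π electrocyclisation joins C2 to C3 and gives flavan-4-yl cation 22, which takes hydride from Et3SiH, the silyl group ending on benzotriazole so that the acid is released. The closest known reaction types are the oxa-Povarov reaction (aryl oxocarbenium ion plus alkene), the 6π-azaelectrocyclisation of N-aryl iminium ions with an ortho vinyl group, the Prins cyclisation and the ionic hydrogenation of flavan-4-yl cations; none has been shown for an O-aryl oxocarbenium ion closing onto an ortho enol ester. The pyran ring F is the only ring closed, by the electrocyclisation, which is 6-endo-trig with respect to both the C=O(+) and the C=C bond. With the aryl group on C2 of the (E)-oxocarbenium ion and the acyloxy group on C3 of the (E)-enol ester both pointing outward, disrotation places them cis, so the enol ester geometry controls C3 relative to C2 (2,3-cis). The absolute configuration is meant to come from the chiral phosphoramide anion paired with 21, which selects the sense of rotation (closest precedent: chiral N-triflylphosphoramide control of Nazarov electrocyclisations), the enantiomer of the acid being chosen so that (2R,3R) results. The step needs bonding through C3 and not C4 of the enol ester (the three oxygens of ring D make cation 22 far more stable than an acyloxycarbenium ion at C3), cyclisation faster than reduction of 21 (silane added slowly) and hydride capture faster than loss of H-3 (no base stronger than benzotriazole is present).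

Step 14
Reactants: 23 tetradeca-O-benzyl procyanidin B-5 3,3'-di-O-gallate
Product: 24 procyanidin B-5 3,3'-di-O-gallate
Conditions: H2 (1 atm), Pd(OH)2 on carbon, THF–MeOH–H2O, rt
Reagents that add atoms: none
Why: Hydrogenolysis of the fourteen benzyl ethers over palladium hydroxide, the usual last step for benzylated procyanidin gallates, should leave the two esters, the interflavan bond and all six stereocentres untouched.

Compound list
1 | (−)-epicatechin, (2R,3R)-2-(3,4-dihydroxyphenyl)chromane-3,5,7-triol | O[C@@H]1Cc2c(O)cc(O)cc2O[C@@H]1c1ccc(O)c(O)c1 | starting material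
2 | 5,7,3',4'-tetra-O-benzyl-(−)-epicatechin (2R,3R) | O[C@@H]1Cc2c(OCc3ccccc3)cc(OCc3ccccc3)cc2O[C@@H]1c1ccc(OCc2ccccc2)c(OCc2ccccc2)c1 | intermediate
3 | 5,7,3',4'-tetra-O-benzyl-4β-(2-ethoxyethoxy)-(−)-epicatechin (2,3-cis, 3,4-trans) | O[C@@H]1[C@@H](OCCOCC)c2c(OCc3ccccc3)cc(OCc3ccccc3)cc2O[C@@H]1c1ccc(OCc2ccccc2)c(OCc2ccccc2)c1 | intermediate
4 | 3,4,5-tris(benzyloxy)benzoyl chloride | O=C(Cl)c1cc(OCc2ccccc2)c(OCc2ccccc2)c(OCc2ccccc2)c1 | starting material
5 | 3-O-[3,4,5-tris(benzyloxy)benzoyl] ester of 3 (C4-activated upper unit) | O=C(O[C@@H]1[C@@H](OCCOCC)c2c(OCc3ccccc3)cc(OCc3ccccc3)cc2O[C@@H]1c1ccc(OCc2ccccc2)c(OCc2ccccc2)c1)c1cc(OCc2ccccc2)c(OCc2ccccc2)c(OCc2ccccc2)c1 | intermediate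
6 | 3,5-bis(benzyloxy)phenol | Oc1cc(OCc2ccccc2)cc(OCc2ccccc2)c1 | starting material
7 | 1-(allyloxy)-3,5-bis(benzyloxy)benzene | C=CCOc1cc(OCc2ccccc2)cc(OCc2ccccc2)c1 | intermediate
8 | 6-allyl-3,5-bis(benzyloxy)cyclohexa-2,4-dien-1-one (racemic, not isolated) | C=CCC1C(=O)C=C(OCc2ccccc2)C=C1OCc1ccccc1 | intermediate
9 | 2-allyl-3,5-bis(benzyloxy)phenol | C=CCc1c(O)cc(OCc2ccccc2)cc1OCc1ccccc1 | intermediate
10 | [2-allyl-3,5-bis(benzyloxy)phenoxy]tri(propan-2-yl)silane | C=CCc1c(O[Si](C(C)C)(C(C)C)C(C)C)cc(OCc2ccccc2)cc1OCc1ccccc1 | intermediate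
11 | flavan-4-yl cation formed from 5 by loss of 2-ethoxyethoxide, C2 and C3 as in 5 (not isolated) | O=C(O[C@@H]1[CH+]c2c(OCc3ccccc3)cc(OCc3ccccc3)cc2O[C@@H]1c1ccc(OCc2ccccc2)c(OCc2ccccc2)c1)c1cc(OCc2ccccc2)c(OCc2ccccc2)c(OCc2ccccc2)c1 | intermediate
12 | 5,7,3',4'-tetra-O-benzyl-3-O-[3,4,5-tris(benzyloxy)benzoyl]-(−)-epicatechin carrying at C4 (β, trans to the 3-O-ester) a 3-allyl-2,6-bis(benzyloxy)-4-[(triisopropylsilyl)oxy]phenyl group | O=C(O[C@@H]1[C@@H](c2c(OCc3ccccc3)cc(O[Si](C(C)C)(C(C)C)C(C)C)c(CC=C)c2OCc2ccccc2)c2c(OCc3ccccc3)cc(OCc3ccccc3)cc2O[C@@H]1c1ccc(OCc2ccccc2)c(OCc2ccccc2)c1)c1cc(OCc2ccccc2)c(OCc2ccccc2)c(OCc2ccccc2)c1 | intermediate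
13 | as 12, with a 3-allyl-2,6-bis(benzyloxy)-4-hydroxyphenyl group at C4β | O=C(O[C@@H]1[C@@H](c2c(OCc3ccccc3)cc(O)c(CC=C)c2OCc2ccccc2)c2c(OCc3ccccc3)cc(OCc3ccccc3)cc2O[C@@H]1c1ccc(OCc2ccccc2)c(OCc2ccccc2)c1)c1cc(OCc2ccccc2)c(OCc2ccccc2)c(OCc2ccccc2)c1 | intermediate
14 | 3,4-bis(benzyloxy)benzaldehyde | O=Cc1ccc(OCc2ccccc2)c(OCc2ccccc2)c1 | starting material
15 | (1H-benzotriazol-1-yl)[3,4-bis(benzyloxy)phenyl]methanol (racemic, not isolated) | OC(c1ccc(OCc2ccccc2)c(OCc2ccccc2)c1)n1nnc2ccccc21 | intermediate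
16 | 1-{chloro[3,4-bis(benzyloxy)phenyl]methyl}-1H-benzotriazole (racemic) | ClC(c1ccc(OCc2ccccc2)c(OCc2ccccc2)c1)n1nnc2ccccc21 | intermediate
17 | as 13, with the phenol oxygen alkylated: 3-allyl-2,6-bis(benzyloxy)-4-{(1H-benzotriazol-1-yl)[3,4-bis(benzyloxy)phenyl]methoxy}phenyl at C4β (both epimers at the N,O-acetal carbon) | O=C(O[C@@H]1[C@@H](c2c(OCc4ccccc4)cc(OC(c3ccc(OCc4ccccc4)c(OCc4ccccc4)c3)n3nnc4ccccc43)c(CC=C)c2OCc2ccccc2)c2c(OCc3ccccc3)cc(OCc3ccccc3)cc2O[C@@H]1c1ccc(OCc2ccccc2)c(OCc2ccccc2)c1)c1cc(OCc2ccccc2)c(OCc2ccccc2)c(OCc2ccccc2)c1 | intermediate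
18 | as 17, with 2,3-dihydroxypropyl in place of allyl (both epimers at the carbinol carbon, not isolated) | O=C(O[C@@H]1[C@@H](c2c(OCc4ccccc4)cc(OC(c3ccc(OCc4ccccc4)c(OCc4ccccc4)c3)n3nnc4ccccc43)c(CC(O)CO)c2OCc2ccccc2)c2c(OCc3ccccc3)cc(OCc3ccccc3)cc2O[C@@H]1c1ccc(OCc2ccccc2)c(OCc2ccccc2)c1)c1cc(OCc2ccccc2)c(OCc2ccccc2)c(OCc2ccccc2)c1 | intermediate
19 | as 17, with 2-oxoethyl in place of allyl (arylacetaldehyde) | O=C(O[C@@H]1[C@@H](c2c(OCc4ccccc4)cc(OC(c3ccc(OCc4ccccc4)c(OCc4ccccc4)c3)n3nnc4ccccc43)c(CC=O)c2OCc2ccccc2)c2c(OCc3ccccc3)cc(OCc3ccccc3)cc2O[C@@H]1c1ccc(OCc2ccccc2)c(OCc2ccccc2)c1)c1cc(OCc2ccccc2)c(OCc2ccccc2)c(OCc2ccccc2)c1 | intermediate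
20 | as 17, with (E)-2-{[3,4,5-tris(benzyloxy)benzoyl]oxy}ethenyl in place of allyl (enol gallate) | O=C(O[C@@H]1[C@@H](c2c(OCc4ccccc4)cc(OC(c3ccc(OCc4ccccc4)c(OCc4ccccc4)c3)n3nnc4ccccc43)c(/C=C/OC(=O)c3cc(OCc4ccccc4)c(OCc4ccccc4)c(OCc4ccccc4)c3)c2OCc2ccccc2)c2c(OCc3ccccc3)cc(OCc3ccccc3)cc2O[C@@H]1c1ccc(OCc2ccccc2)c(OCc2ccccc2)c1)c1cc(OCc2ccccc2)c(OCc2ccccc2)c(OCc2ccccc2)c1 | intermediate
21 | aryloxycarbenium ion formed from 20 by loss of benzotriazolide: O1 of ring D doubly bonded to the CH that carries the 3,4-bis(benzyloxy)phenyl group (not isolated) | O=C(O[C@@H]1[C@@H](c2c(OCc4ccccc4)cc([O+]=Cc3ccc(OCc4ccccc4)c(OCc4ccccc4)c3)c(/C=C/OC(=O)c3cc(OCc4ccccc4)c(OCc4ccccc4)c(OCc4ccccc4)c3)c2OCc2ccccc2)c2c(OCc3ccccc3)cc(OCc3ccccc3)cc2O[C@@H]1c1ccc(OCc2ccccc2)c(OCc2ccccc2)c1)c1cc(OCc2ccccc2)c(OCc2ccccc2)c(OCc2ccccc2)c1 | intermediate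
22 | flavan-4-yl cation of ring F with (2R,3R) configuration (2,3-cis), ring F closed and C4 cationic (not isolated) | O=C(O[C@@H]1[C@@H](c2c(OCc4ccccc4)cc3c(c2OCc2ccccc2)[CH+][C@@H](OC(=O)c2cc(OCc4ccccc4)c(OCc4ccccc4)c(OCc4ccccc4)c2)[C@@H](c2ccc(OCc4ccccc4)c(OCc4ccccc4)c2)O3)c2c(OCc3ccccc3)cc(OCc3ccccc3)cc2O[C@@H]1c1ccc(OCc2ccccc2)c(OCc2ccccc2)c1)c1cc(OCc2ccccc2)c(OCc2ccccc2)c(OCc2ccccc2)c1 | intermediate
23 | tetradeca-O-benzyl procyanidin B-5 3,3'-di-O-gallate: both units 5,7,3',4'-tetra-O-benzyl-(−)-epicatechin 3-O-[3,4,5-tris(benzyloxy)benzoate], joined 4β→6 | O=C(O[C@@H]1[C@@H](c2c(OCc4ccccc4)cc3c(c2OCc2ccccc2)C[C@@H](OC(=O)c2cc(OCc4ccccc4)c(OCc4ccccc4)c(OCc4ccccc4)c2)[C@@H](c2ccc(OCc4ccccc4)c(OCc4ccccc4)c2)O3)c2c(OCc3ccccc3)cc(OCc3ccccc3)cc2O[C@@H]1c1ccc(OCc2ccccc2)c(OCc2ccccc2)c1)c1cc(OCc2ccccc2)c(OCc2ccccc2)c(OCc2ccccc2)c1 | intermediate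
24 | procyanidin B-5 3,3'-di-O-gallate, (−)-epicatechin 3-O-gallate-(4β→6)-(−)-epicatechin 3-O-gallate | O=C(O[C@@H]1[C@@H](c2c(O)cc3c(c2O)C[C@@H](OC(=O)c2cc(O)c(O)c(O)c2)[C@@H](c2ccc(O)c(O)c2)O3)c2c(O)cc(O)cc2O[C@@H]1c1ccc(O)c(O)c1)c1cc(O)c(O)c(O)c1 | target

Total step count: 14. Longest linear sequence: 10 steps (steps 1, 2, 3, 7, 8, 10, 11, 12, 13, 14; the branch through steps 4, 5, 6 is equally long).

Steps most likely to fail

Step 13 (Proposed new method). What may go wrong: reduction of the oxocarbenium ion by the silane before ring closure, bond formation through C4 of the enol ester instead of C3, loss of H-3 from the cyclised cation before hydride capture, or poor control of the sense of rotation by the chiral anion (poor facial selectivity, giving the (2S,3S) diastereomer). The fallback uses known chemistry only, sets out from compounds 2, 4 and 5 and rejoins the route at compound 24. Compound 2 is acylated with 4 (4-(dimethylamino)pyridine, pyridine) to hepta-O-benzyl-(−)-epicatechin 3-O-gallate F1. N-Bromosuccinimide brominates the position next to the ring oxygen and gives the 8-bromo derivative F2. With C8 blocked, Me3SiOSO2CF3-mediated Friedel–Crafts coupling of F2 with 5 can take place only at C6 and should give the brominated 4β→6 dimer F3. Hydrogenolysis over Pd(OH)2 on carbon in the presence of Et3N removes the fourteen benzyl groups and the bromine and gives 24.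

Step 7. What may go wrong: poor regioselectivity (attack at the ring carbon beside the silyl ether instead of the one para to it), or slow alkylation at a carbon flanked by two benzyloxy groups so that self-condensation of the electrophile competes. The fallback sets out from compounds 9 and 5 and rejoins the route at compound 13. Phenol 9 is brominated ortho to the hydroxyl group (N-bromosuccinimide, catalytic i-Pr2NH, CH2Cl2) to 2-allyl-6-bromo-3,5-bis(benzyloxy)phenol F4, which has one free aromatic position left. Coupling with 5 (Me3SiOSO2CF3, CH2Cl2, −78 °C) then gives the bromophenol dimer F5. Radical hydrodebromination (Bu3SnH, azobisisobutyronitrile, toluene, 90 °C) gives 13.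

Step 11. What may go wrong: hydrolysis of the N,O-acetal in the aqueous oxidising medium and aldol-type decay of the arylacetaldehyde during isolation. The fallback changes the order of events so that the acetal is made last; it sets out from compound 12 and rejoins the route at compound 20. Lemieux–Johnson oxidation of the silyl ether gives the silyl-protected arylacetaldehyde F6. Enol acylation with 4 (Et3N, 4-(dimethylamino)pyridine) gives the silyl-protected (E)-enol gallate F7. Buffered desilylation (Bu4NF, AcOH) gives the phenolic enol gallate F8. Alkylation with chloride 16 under a hindered amine (i-Pr2NEt, CH2Cl2, 0 °C), which avoids a free phenoxide next to the enol ester, gives 20.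

Further compounds
F1 | step 13 | 5,7,3',4'-tetra-O-benzyl-(−)-epicatechin 3-O-[3,4,5-tris(benzyloxy)benzoate] | O=C(O[C@@H]1Cc2c(OCc3ccccc3)cc(OCc3ccccc3)cc2O[C@@H]1c1ccc(OCc2ccccc2)c(OCc2ccccc2)c1)c1cc(OCc2ccccc2)c(OCc2ccccc2)c(OCc2ccccc2)c1
F2 | step 13 | 8-bromo derivative of F1 | O=C(O[C@@H]1Cc2c(OCc3ccccc3)cc(OCc3ccccc3)c(Br)c2O[C@@H]1c1ccc(OCc2ccccc2)c(OCc2ccccc2)c1)c1cc(OCc2ccccc2)c(OCc2ccccc2)c(OCc2ccccc2)c1
F3 | step 13 | 8-bromo derivative (lower unit) of tetradeca-O-benzyl procyanidin B-5 3,3'-di-O-gallate | O=C(O[C@@H]1[C@@H](c2c(OCc4ccccc4)c(Br)c3c(c2OCc2ccccc2)C[C@@H](OC(=O)c2cc(OCc4ccccc4)c(OCc4ccccc4)c(OCc4ccccc4)c2)[C@@H](c2ccc(OCc4ccccc4)c(OCc4ccccc4)c2)O3)c2c(OCc3ccccc3)cc(OCc3ccccc3)cc2O[C@@H]1c1ccc(OCc2ccccc2)c(OCc2ccccc2)c1)c1cc(OCc2ccccc2)c(OCc2ccccc2)c(OCc2ccccc2)c1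
F4 | step 7 | 2-allyl-6-bromo-3,5-bis(benzyloxy)phenol | C=CCc1c(O)c(Br)c(OCc2ccccc2)cc1OCc1ccccc1
F5 | step 7 | as compound 13, with bromine on the ring D carbon between the hydroxyl group and a benzyloxy group | O=C(O[C@@H]1[C@@H](c2c(OCc3ccccc3)c(Br)c(O)c(CC=C)c2OCc2ccccc2)c2c(OCc3ccccc3)cc(OCc3ccccc3)cc2O[C@@H]1c1ccc(OCc2ccccc2)c(OCc2ccccc2)c1)c1cc(OCc2ccccc2)c(OCc2ccccc2)c(OCc2ccccc2)c1
F6 | step 11 | as compound 12, with 2-oxoethyl in place of allyl | O=C(O[C@@H]1[C@@H](c2c(OCc3ccccc3)cc(O[Si](C(C)C)(C(C)C)C(C)C)c(CC=O)c2OCc2ccccc2)c2c(OCc3ccccc3)cc(OCc3ccccc3)cc2O[C@@H]1c1ccc(OCc2ccccc2)c(OCc2ccccc2)c1)c1cc(OCc2ccccc2)c(OCc2ccccc2)c(OCc2ccccc2)c1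
F7 | step 11 | as compound 12, with (E)-2-{[3,4,5-tris(benzyloxy)benzoyl]oxy}ethenyl in place of allyl | O=C(O[C@@H]1[C@@H](c2c(OCc4ccccc4)cc(O[Si](C(C)C)(C(C)C)C(C)C)c(/C=C/OC(=O)c3cc(OCc4ccccc4)c(OCc4ccccc4)c(OCc4ccccc4)c3)c2OCc2ccccc2)c2c(OCc3ccccc3)cc(OCc3ccccc3)cc2O[C@@H]1c1ccc(OCc2ccccc2)c(OCc2ccccc2)c1)c1cc(OCc2ccccc2)c(OCc2ccccc2)c(OCc2ccccc2)c1
F8 | step 11 | as F7, with a free hydroxyl group in place of the silyl ether | O=C(O[C@@H]1[C@@H](c2c(OCc4ccccc4)cc(O)c(/C=C/OC(=O)c3cc(OCc4ccccc4)c(OCc4ccccc4)c(OCc4ccccc4)c3)c2OCc2ccccc2)c2c(OCc3ccccc3)cc(OCc3ccccc3)cc2O[C@@H]1c1ccc(OCc2ccccc2)c(OCc2ccccc2)c1)c1cc(OCc2ccccc2)c(OCc2ccccc2)c(OCc2ccccc2)c1
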